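**Strategy.** The route rests on forming the ring-fusion bond C3a–C7a (benzofuran numbering), common to the dihydrofuran and the six-membered carbocycle, after O1–C7a is already in place. Thermolysis of a 3-alkoxycyclobutenone should release a vinylketene that adds (2+2) to an acyl ynol ether tethered through O1. Strain-driven 4π opening, 6π closure and tautomerisation should then deliver, in one operation, the 7-acyl-4,6-dioxygenated 2,3-dihydrobenzofuran as a single regioisomer. The step exploits the 1,3,5-oxygenation of the carbocycle (C6 from the ketene carbonyl, C4 and C7a from two ynol ethers). The precursor is a monocyclic cyclobutenone with an alkoxy-ynone side chain; the gem-diprenyl C5 is installed last by alkylative dearomatisation.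

Key step: step 6

Remark: the target is a tautomeric triketone, drawn and named as its chelated exocyclic enol; its only stereocenter (C2 of the dihydrofuran) is R. Ketene for step 5 is taken as a reagent generated by pyrolysis of acetone.

**Step 1**
Reactants: 1 methyl (2R)-oxirane-2-carboxylate
Product: 2 2-[(2R)-oxiran-2-yl]propan-2-ol
Conditions: MeMgCl (2.1 equiv), THF, −78 → −40 °C; aq. NH4Cl
Reagents that add atoms: methylmagnesium chloride, C[Mg]Cl
Why: Double Grignard addition to the ester is faster at low temperature than opening of the epoxide, and the stereocenter, which is not touched, keeps its R configuration.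

**Step 2**
Reactants: 2 2-[(2R)-oxiran-2-yl]propan-2-ol
Product: 3 triethyl({2-[(2R)-oxiran-2-yl]propan-2-yl}oxy)silane
Conditions: TESOTf, 2,6-lutidine, CH2Cl2, −78 °C
Reagents that add atoms: triethylsilyl trifluoromethanesulfonate, CC[Si](CC)(CC)OS(=O)(=O)C(F)(F)F
Why: Silylation of the hindered tertiary alcohol with a silyl triflate and a hindered base leaves the epoxide intact and masks the hydroxyl that would otherwise trap the ketenes of steps 5 and 6.

**Step 3**
Reactants: 3 triethyl({2-[(2R)-oxiran-2-yl]propan-2-yl}oxy)silane and 4 2-(trimethylsilyl)ethanol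
Product: 7 (3R)-2-methyl-2-[(triethylsilyl)oxy]-6-[2-(trimethylsilyl)ethoxy]hex-5-yn-3-ol, via dichlorovinyl ether 5 (not isolated), via lithium alkynyl ether 6 (not isolated)
Conditions: 4, KH, THF, 0 °C; Cl2C=CHCl, 0 °C → rt; n-BuLi (2.0 equiv), −78 °C; then 3, BF3·OEt2, −78 °C; aq. NaHCO3
Reagents that add atoms: trichloroethylene, ClC=C(Cl)Cl
Why: The alkoxide adds to dichloroacetylene formed from trichloroethylene, n-BuLi converts the dichlorovinyl ether into the lithium alkynyl ether (dichlorovinyl ether route to ynol ethers), and BF3-promoted epoxide opening by this acetylide occurs at the unsubstituted carbon, so the C–O bond of the stereocenter is retained.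

**Step 4**
Reactants: 7 (3R)-2-methyl-2-[(triethylsilyl)oxy]-6-[2-(trimethylsilyl)ethoxy]hex-5-yn-3-ol
Product: 10 4-methyl-1-({(3R)-2-methyl-2-[(triethylsilyl)oxy]-6-[2-(trimethylsilyl)ethoxy]hex-5-yn-3-yl}oxy)pent-1-yn-3-one, via dichlorovinyl ether 8 (not isolated), via lithium alkynyl ether 9 (not isolated)
Conditions: KH, THF, 0 °C; Cl2C=CHCl, rt; n-BuLi (2.1 equiv), −78 °C; i-PrC(O)N(OMe)Me, −78 → −20 °C; aq. NH4Cl
Reagents that add atoms: trichloroethylene, ClC=C(Cl)Cl; N-methoxy-N,2-dimethylpropanamide, CC(C)C(=O)N(C)OC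
Why: The same dichlorovinyl ether route on the secondary alkoxide gives a lithium alkynyl ether whose acylation by the Weinreb amide stops at the ketone through the chelated tetrahedral adduct, with the O–C bond of the stereocenter untouched.

**Step 5**
Reactants: 10 4-methyl-1-({(3R)-2-methyl-2-[(triethylsilyl)oxy]-6-[2-(trimethylsilyl)ethoxy]hex-5-yn-3-yl}oxy)pent-1-yn-3-one
Product: 11 2-{(2R)-3-methyl-2-[(4-methyl-3-oxopent-1-yn-1-yl)oxy]-3-[(triethylsilyl)oxy]butyl}-3-[2-(trimethylsilyl)ethoxy]cyclobut-2-en-1-one
Conditions: ketene (excess, generated by pyrolysis of acetone), CH2Cl2, 0 °C → rt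
Reagents that add atoms: ketene, C=C=O
Why: Ketene–alkyne (2+2) cycloaddition joins the ketene carbonyl carbon to the nucleophilic β-carbon of the electron-rich ynol ether to give the 3-alkoxycyclobutenone, while the acyl-substituted ynol ether is too electron-poor to react intermolecularly.

**Step 6**
Reactants: 11 2-{(2R)-3-methyl-2-[(4-methyl-3-oxopent-1-yn-1-yl)oxy]-3-[(triethylsilyl)oxy]butyl}-3-[2-(trimethylsilyl)ethoxy]cyclobut-2-en-1-one
Product: 16 1-[(2R)-6-hydroxy-2-{2-[(triethylsilyl)oxy]propan-2-yl}-4-[2-(trimethylsilyl)ethoxy]-2,3-dihydro-1-benzofuran-7-yl]-2-methylpropan-1-one, via vinylketene 12 (not isolated), via bicyclic cyclobutenone 13 (not isolated), via dienylketene 14 (not isolated), via cyclohexadienone 15 (not isolated)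
Conditions: toluene (0.01 M), 80 → 110 °C
Reagents that add atoms: none
Why: Proposed new method: heating should open cyclobutenone 11 (4π-electrocyclic, strain release) to vinylketene 12, which adds (2+2) to the tethered ynol ether with the ketene α-carbon on the O-bearing alkyne carbon (the C3a–C7a bond) and the ketene carbonyl carbon on the acyl-bearing carbon; the strained bicyclic cyclobutenone 13 opens (4π) to dienylketene 14, which closes by 6π-electrocyclisation to 15 and tautomerises to phenol 16. The closest known reaction type is the Danheiser benzannulation of cyclobutenone-derived vinylketenes with alkoxy- or siloxyalkynes, here made intramolecular through the ynol ether oxygen and applied to an acyl-substituted ynol ether. The dihydrofuran closes in the (2+2) step across a three-atom tether (bicyclo[3.2.0] mode, the favoured one for intramolecular ketene cycloadditions), and the carbocycle closes by disrotatory 6π-electrocyclisation of a dienylketene whose cis geometry is enforced by the new five-membered ring. No new stereocenter remains: C2 is carried unchanged from 1 and the ring-fusion stereocenter of 13 is erased on ring opening. The step needs regioselective (2+2) addition in competition with ketene dimerisation and retro-ene loss of the ynol ether; the tether, the matched polarisation of the push–pull alkyne (nucleophilic acyl-bearing carbon, electrophilic O-bearing carbon) and high dilution should secure it.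

**Step 7**
Reactants: 16 1-[(2R)-6-hydroxy-2-{2-[(triethylsilyl)oxy]propan-2-yl}-4-[2-(trimethylsilyl)ethoxy]-2,3-dihydro-1-benzofuran-7-yl]-2-methylpropan-1-one
Product: 17 1-[(2R)-4,6-dihydroxy-2-(2-hydroxypropan-2-yl)-2,3-dihydro-1-benzofuran-7-yl]-2-methylpropan-1-one
Conditions: Bu4NF (4 equiv), DMF, 60 °C; aq. NH4Cl
Reagents that add atoms: none
Why: Fluoride attack on silicon triggers β-elimination of ethene from the 2-(trimethylsilyl)ethyl aryl ether, whose para-acyl phenoxide is a good leaving group, and cleaves the tertiary triethylsilyl ether in the same operation.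

**Step 8**
Reactants: 17 1-[(2R)-4,6-dihydroxy-2-(2-hydroxypropan-2-yl)-2,3-dihydro-1-benzofuran-7-yl]-2-methylpropan-1-one and 18 1-bromo-3-methylbut-2-ene (prenyl bromide)
Product: 20 garcinielliptone HC, (2R)-7-(1-hydroxy-2-methylpropylidene)-2-(2-hydroxypropan-2-yl)-5,5-bis(3-methylbut-2-en-1-yl)-2,3-dihydro-1-benzofuran-4,6(5H,7H)-dione, via monoprenyl phenol 19 (not isolated)
Conditions: 18 (2.3 equiv), KOH (10% aq.), 0 °C → rt; then HCl to pH 3
Reagents that add atoms: none
Why: Alkylative dearomatisation: the acylphloroglucinol-type dianion is C-prenylated twice at C5, the only unsubstituted ring carbon flanked by two oxygens, as in the classical synthesis of lupulones, so that no new stereocenter arises and C2 is unaffected.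

**Compound list**
1 | methyl (2R)-oxirane-2-carboxylate | COC(=O)[C@H]1CO1 | starting material
2 | 2-[(2R)-oxiran-2-yl]propan-2-ol | CC(C)(O)[C@H]1CO1 | intermediate
3 | triethyl({2-[(2R)-oxiran-2-yl]propan-2-yl}oxy)silane | CC[Si](CC)(CC)OC(C)(C)[C@H]1CO1 | intermediate
4 | 2-(trimethylsilyl)ethanol | C[Si](C)(C)CCO | starting material
5 | (E)-1,2-dichlorovinyl 2-(trimethylsilyl)ethyl ether | C[Si](C)(C)CCO/C(Cl)=C\Cl | intermediate (not isolated)
6 | lithium [2-(trimethylsilyl)ethoxy]acetylide | C[Si](C)(C)CCOC#C[Li] | intermediate (not isolated)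
7 | (3R)-2-methyl-2-[(triethylsilyl)oxy]-6-[2-(trimethylsilyl)ethoxy]hex-5-yn-3-ol | C[Si](C)(C)CCOC#CC[C@@H](O)C(C)(C)O[Si](CC)(CC)CC | intermediate
8 | (E)-1,2-dichlorovinyl ether of 7 | C[Si](C)(C)CCOC#CC[C@@H](O/C(Cl)=C\Cl)C(C)(C)O[Si](CC)(CC)CC | intermediate (not isolated)
9 | lithium alkynyl ether of 7 | C[Si](C)(C)CCOC#CC[C@@H](OC#C[Li])C(C)(C)O[Si](CC)(CC)CC | intermediate (not isolated)
10 | 4-methyl-1-({(3R)-2-methyl-2-[(triethylsilyl)oxy]-6-[2-(trimethylsilyl)ethoxy]hex-5-yn-3-yl}oxy)pent-1-yn-3-one | C[Si](C)(C)CCOC#CC[C@@H](OC#CC(=O)C(C)C)C(C)(C)O[Si](CC)(CC)CC | intermediate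
11 | 2-{(2R)-3-methyl-2-[(4-methyl-3-oxopent-1-yn-1-yl)oxy]-3-[(triethylsilyl)oxy]butyl}-3-[2-(trimethylsilyl)ethoxy]cyclobut-2-en-1-one | O=C1CC(OCC[Si](C)(C)C)=C1C[C@@H](OC#CC(=O)C(C)C)C(C)(C)O[Si](CC)(CC)CC | intermediate
12 | vinylketene from ring opening of 11 | O=C=C(C[C@@H](OC#CC(=O)C(C)C)C(C)(C)O[Si](CC)(CC)CC)C(=C)OCC[Si](C)(C)C | intermediate (not isolated)
13 | 2-oxabicyclo[3.2.0]heptenone from the (2+2) addition (ring-fusion carbon as either epimer) | O=C1C(C(=O)C(C)C)=C2O[C@@H](C(C)(C)O[Si](CC)(CC)CC)CC12C(=C)OCC[Si](C)(C)C | intermediate (not isolated)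
14 | dienylketene from ring opening of 13 | O=C=C(C(=O)C(C)C)C1=C(C(=C)OCC[Si](C)(C)C)C[C@H](C(C)(C)O[Si](CC)(CC)CC)O1 | intermediate (not isolated)
15 | cyclohexa-2,4-dienone tautomer of 16 | O=C1CC(OCC[Si](C)(C)C)=C2C[C@H](C(C)(C)O[Si](CC)(CC)CC)OC2=C1C(=O)C(C)C | intermediate (not isolated)
16 | 1-[(2R)-6-hydroxy-2-{2-[(triethylsilyl)oxy]propan-2-yl}-4-[2-(trimethylsilyl)ethoxy]-2,3-dihydro-1-benzofuran-7-yl]-2-methylpropan-1-one | CC(C)C(=O)c1c(O)cc(OCC[Si](C)(C)C)c2C[C@H](C(C)(C)O[Si](CC)(CC)CC)Oc12 | intermediate
17 | 1-[(2R)-4,6-dihydroxy-2-(2-hydroxypropan-2-yl)-2,3-dihydro-1-benzofuran-7-yl]-2-methylpropan-1-one | CC(C)C(=O)c1c(O)cc(O)c2C[C@H](C(C)(C)O)Oc12 | intermediate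
18 | 1-bromo-3-methylbut-2-ene (prenyl bromide) | CC(C)=CCBr | starting material
19 | 1-[(2R)-4,6-dihydroxy-2-(2-hydroxypropan-2-yl)-5-(3-methylbut-2-en-1-yl)-2,3-dihydro-1-benzofuran-7-yl]-2-methylpropan-1-one | CC(C)C(=O)c1c(O)c(CC=C(C)C)c(O)c2C[C@H](C(C)(C)O)Oc12 | intermediate (not isolated)
20 | garcinielliptone HC, (2R)-7-(1-hydroxy-2-methylpropylidene)-2-(2-hydroxypropan-2-yl)-5,5-bis(3-methylbut-2-en-1-yl)-2,3-dihydro-1-benzofuran-4,6(5H,7H)-dione | CC(C)=CCC1(CC=C(C)C)C(=O)C2=C(O[C@@H](C(C)(C)O)C2)/C(=C(/O)C(C)C)C1=O | target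

**Totals.** Total step count: 8. Longest linear sequence: 8 steps (1 → 20).

**Steps most likely to fail**

Step 6 (new method). The acyl-deactivated ynol ether may not capture the vinylketene before retro-ene fragmentation of the secondary alkyl ynol ether or ketene dimerisation takes over. The fallback uses known biomimetic chemistry, sets out from 18 and returns to the route at 17. Commercial 2,4,6-trihydroxyisobutyrophenone F1 would be mono-C-prenylated with 18 (aq. KOH, 0 °C) to 3-prenylphlorisobutyrophenone F2. Persilylation (TBSOTf, 2,6-lutidine) would give the tris(tert-butyldimethylsilyl) ether F3. Shi epoxidation with the L-fructose-derived enantiomer of the ketone catalyst and KHSO5 (buffered with K2CO3) should give the (S)-epoxide F4. Bu4NF would then free the phenoxides, and the one ortho to the acyl group should open the epoxide 5-exo with inversion to give 17, which would have to be separated from the regioisomer closed through the other oxygen. This regiochemical ambiguity is what the main route avoids.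

Step 5. Capture of gaseous ketene may be incomplete because of dimerisation to diketene, and the moisture-sensitive ynol ethers may be lost during the long exposure. The fallback sets out from 10 and returns at 11. N,N-Dimethylacetamide, Tf2O and 2,4,6-collidine in CH2Cl2 (−20 °C → rt) would generate the much more electrophilic N,N-dimethylketeniminium triflate F5. Its (2+2) cycloaddition to the alkoxyalkyne of 10 should give the cyclobutenyliminium triflate F6, and hydrolysis with aq. NaHCO3 would return 11.

Step 8. O-Prenylation may compete with the second, dearomatising C-alkylation at the hindered C5. The fallback sets out from 17 and returns at 20. Double C-allylation with allyl methyl carbonate and Pd(PPh3)4 in THF, in which O-allyl products are funnelled to the C-allylated dienone through the π-allyl complex, should give the 5,5-diallyl compound F7. Cross-metathesis of both allyl groups with 2-methyl-2-butene (second-generation Grubbs catalyst RuCl2(=CHPh)(PCy3)(H2IMes), CH2Cl2, 40 °C) would then give 20.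

**Further compounds**
F1 | step 6 | 2,4,6-trihydroxyisobutyrophenone | CC(C)C(=O)c1c(O)cc(O)cc1O
F2 | step 6 | 2-methyl-1-[2,4,6-trihydroxy-3-(3-methylbut-2-en-1-yl)phenyl]propan-1-one | CC(C)C(=O)c1c(O)cc(O)c(CC=C(C)C)c1O
F3 | step 6 | tris(tert-butyldimethylsilyl) ether of F2 | CC(C)C(=O)c1c(O[Si](C)(C)C(C)(C)C)cc(O[Si](C)(C)C(C)(C)C)c(CC=C(C)C)c1O[Si](C)(C)C(C)(C)C
F4 | step 6 | (S)-epoxide of F3 | CC(C)C(=O)c1c(O[Si](C)(C)C(C)(C)C)cc(O[Si](C)(C)C(C)(C)C)c(C[C@@H]2OC2(C)C)c1O[Si](C)(C)C(C)(C)C
F5 | step 5 | N,N-dimethylketeniminium trifluoromethanesulfonate | C=C=[N+](C)C.[O-]S(=O)(=O)C(F)(F)F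
F6 | step 5 | cyclobutenyliminium trifluoromethanesulfonate corresponding to 11 | C[N+](C)=C1CC(OCC[Si](C)(C)C)=C1C[C@@H](OC#CC(=O)C(C)C)C(C)(C)O[Si](CC)(CC)CC.[O-]S(=O)(=O)C(F)(F)F
F7 | step 8 | (2R)-5,5-diallyl-7-(1-hydroxy-2-methylpropylidene)-2-(2-hydroxypropan-2-yl)-2,3-dihydro-1-benzofuran-4,6(5H,7H)-dione | C=CCC1(CC=C)C(=O)C2=C(O[C@@H](C(C)(C)O)C2)/C(=C(/O)C(C)C)C1=O
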